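**Plan**

Retrosynthesis: (1) the CH2–CH2 link between ring A (the cyclohexenone) and ring B (the 1,2-dioxane) is cut as a C=C bond (Horner–Wadsworth–Emmons) into ring-A phosphonate 12 and peroxy aldehyde 28; (2) ring A is cut at C5–C6 (aldol condensation) and then at C3–C4 (Michael addition) into 2-methylpropanal and an acylallenylphosphonate; (3) ring B is cut at O2–C3 (SN2) and O1–C6 (epoxide opening by H2O2), which leads back to geranyl acetate.
Forward: ring A arises first, one oxidation level too high (a 4,4-dimethylcyclohexa-2,5-dienone), by closure of C5–C6; ring B is built separately on the geranyl chain; the halves are joined by olefination, and one diimide reduction at the end removes both helper C=C bonds (C5=C6 of ring A and the link) without touching the O–O bond.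
Enabling feature: in ring A the quaternary gem-dimethyl carbon C4 makes the adjacent aldehyde carbon C5 of the open-chain precursor non-enolisable (acceptor only), and the phosphonate-bearing CH2 on C3 (γ to the C1 ketone) lets the tetrasubstituted C2=C3 bond equilibrate, so all isomers of the keto aldehyde funnel through the one whose acetyl CH3 (the future C6) can reach C5.
Stereochemistry: the α-methyl carbon and C3 of ring B come from a Brown (Z)-crotylboration (syn), C3 then being inverted in the ring-closing hydroperoxide SN2; C6 of ring B comes from a Sharpless epoxidation followed by invertive perhydrolysis at the tertiary epoxide carbon.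

Key step: step 4

Remark: ring A = cyclohexenone with C1 (C=O), C2 (CH3), C3 (side chain), C4 (CMe2), C5, C6; ring B = 1,2-dioxane with O1, O2, C3 (bears the propanoate) and C6 (quaternary). Reagent 16 is assumed to be made beforehand by the standard Brown protocol from (+)-B-methoxydiisopinocampheylborane and cis-2-butene. Compounds 3 and 6 are racemic and 11 is an isomer mixture; all of this is erased in step 4.

**Route**

Step 1
Reactants: 1 butane-2,3-dione; 2 ethynylmagnesium bromide
Product: 3 3-hydroxy-3-methylpent-4-yn-2-one (racemic)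
Conditions: 2 (THF solution) added slowly to 1 (3 equiv), THF, −78 °C; then sat. aq NH4Cl
Reagents that add atoms: none
Why: Grignard 1,2-addition of the alkynyl nucleophile to one carbonyl group of the symmetrical 1,2-diketone should stop at mono-addition when the reagent is added to an excess of 1 at low temperature, and the new carbinol centre is racemic and is erased in step 2.

Step 2
Reactants: 3 3-hydroxy-3-methylpent-4-yn-2-one; 4 diethyl chlorophosphite
Product: 6 diethyl (3-methyl-4-oxopenta-1,2-dien-1-yl)phosphonate (racemic allene), via propargyl phosphite 5 (not isolated)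
Conditions: Et3N, CH2Cl2, −78 °C → rt
Reagents that add atoms: none
Why: O-phosphitylation of the tertiary propargylic alcohol gives phosphite 5, which should undergo the well-known [2,3]-sigmatropic propargyl phosphite to allenylphosphonate rearrangement on warming, placing the P=O and C=O acceptors on the two ends of the allene.

Step 3
Reactants: 6 diethyl (3-methyl-4-oxopenta-1,2-dien-1-yl)phosphonate; 7 2-methylpropanal; 8 pyrrolidine
Product: 11 diethyl [3-methyl-2-(2-methyl-1-oxopropan-2-yl)-4-oxopent-2-en-1-yl]phosphonate (E/Z mixture), via enamine 9 (not isolated), via aminodihydropyran adduct 10 (not isolated)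
Conditions: 7 + 8, 4 Å MS, Et2O, 0 °C → rt; then 6, MeCN, 0 °C → rt; then aq AcOH/NaOAc (pH 5), rt
Reagents that add atoms: water, O
Why: Stork enamine Michael addition, in which the nucleophilic carbon of enamine 9 attacks the central allene carbon of 6 (the β-position of both the enone and the vinylphosphonate) so that the quaternary C4 and the C3–C4 bond of ring A are formed, and mild hydrolysis of adduct 10 releases the aldehyde; no stereocentre survives and the tetrasubstituted C=C is obtained as an isomer mixture.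

Step 4
Reactants: 11 diethyl [3-methyl-2-(2-methyl-1-oxopropan-2-yl)-4-oxopent-2-en-1-yl]phosphonate (E/Z mixture)
Product: 12 diethyl [(2,6,6-trimethyl-3-oxocyclohexa-1,4-dien-1-yl)methyl]phosphonate
Conditions: pyrrolidine (0.3 equiv), AcOH (0.3 equiv), PhMe (0.05 M), 4 Å MS, 70 °C
Reagents that add atoms: none
Why: Pyrrolidinium acetate condenses reversibly with both carbonyl groups: the ketone gives iminium and dienamine species through which the E and Z isomers of 11 (and any deconjugated vinylphosphonate tautomer) interconvert by removal and return of a proton at the doubly activated CH2–P carbon, while the aldehyde gives a reactive iminium ion. Only in the isomer with the acetyl group cis to the CMe2–CHO arm (formally E) can the enamine carbon derived from the acetyl CH3 (C6) reach C5, so the whole mixture should drain through this isomer in a dynamic, stereoconvergent ring closure, and loss of amine and water then gives the C5=C6 double bond. The closest known reaction is the Stork enamine, Robinson-type annulation of 2-methylpropanal with methyl vinyl ketone to 4,4-dimethylcyclohex-2-enone, which also ends in an intramolecular aldol (Mannich) condensation. Ring A closes in the 6-(enolendo)-exo-trig mode. No stereocentre is formed. The step needs site selectivity for C6 over the other nucleophilic carbons (CH2–P and C2), which is secured because those could only give four-membered rings and because C5, flanked by the quaternary C4, can neither enolise nor self-condense.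

Step 5
Reactants: 13 geranyl acetate
Product: 15 (2E)-3-methyl-6-oxohex-2-en-1-yl acetate, via ozonide 14 (not isolated)
Conditions: O3 (1.0 equiv), CH2Cl2, −78 °C; then Me2S, −78 °C → rt
Reagents that add atoms: ozone, [O-][O+]=O
Why: Ozonolysis with reductive work-up should cleave only the remote, more electron-rich trisubstituted 6,7-alkene, because the 2,3-alkene is deactivated by the allylic acetoxy group and ozone is limited to one equivalent.

Step 6
Reactants: 15 (2E)-3-methyl-6-oxohex-2-en-1-yl acetate; 16 (Z)-crotyldiisopinocampheylborane with Ipc groups from (−)-α-pinene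
Product: 18 (2E,6S,7S)-6-hydroxy-3,7-dimethylnona-2,8-dien-1-yl acetate, via borinate 17 (not isolated)
Conditions: THF/Et2O, −78 °C; then NaOAc, 30% H2O2, H2O, 0 °C → rt
Reagents that add atoms: none
Why: Brown asymmetric crotylboration through a chair Zimmerman–Traxler transition state, in which the (Z)-crotyl geometry fixes the syn relationship of OH and CH3 and the Ipc groups derived from (−)-α-pinene direct the transfer to the Re face of the aldehyde, setting (6S,7S).

Step 7
Reactants: 18 (2E,6S,7S)-6-hydroxy-3,7-dimethylnona-2,8-dien-1-yl acetate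
Product: 19 (2E,6S,7S)-3,7-dimethyl-6-(methylsulfonyloxy)nona-2,8-dien-1-yl acetate
Conditions: MsCl, Et3N, CH2Cl2, 0 °C
Reagents that add atoms: methanesulfonyl chloride, CS(=O)(=O)Cl
Why: Sulfonylation on oxygen turns the carbinol carbon (the future C3 of ring B) into an SN2 electrophile with its configuration untouched.

Step 8
Reactants: 19 (2E,6S,7S)-3,7-dimethyl-6-(methylsulfonyloxy)nona-2,8-dien-1-yl acetate
Product: 20 (3S,4S,7E)-9-hydroxy-3,7-dimethylnona-1,7-dien-4-yl methanesulfonate
Conditions: K2CO3 (0.2 equiv), MeOH, 0 °C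
Reagents that add atoms: none
Why: Carbonate-catalysed transesterification (Zemplén-type methanolysis) removes the allylic acetate, while the secondary mesylate is inert to methanol and catalytic carbonate at 0 °C.

Step 9
Reactants: 20 (3S,4S,7E)-9-hydroxy-3,7-dimethylnona-1,7-dien-4-yl methanesulfonate
Product: 21 {(2R,3R)-3-methyl-3-[(3S,4S)-4-methyl-3-(methylsulfonyloxy)hex-5-en-1-yl]oxiran-2-yl}methanol
Conditions: Ti(OiPr)4 (cat.), D-(−)-diethyl tartrate (cat.), tBuOOH, 4 Å MS, CH2Cl2, −20 °C
Reagents that add atoms: tert-butyl hydroperoxide, CC(C)(C)OO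
Why: Sharpless asymmetric epoxidation of the (E)-trisubstituted allylic alcohol, in which the D-(−)-tartrate ligand delivers oxygen to the face that gives the (2R,3R)-epoxy alcohol under reagent control, and the isolated vinyl group does not react.

Step 10
Reactants: 21 {(2R,3R)-3-methyl-3-[(3S,4S)-4-methyl-3-(methylsulfonyloxy)hex-5-en-1-yl]oxiran-2-yl}methanol
Product: 22 (3S,4S,7S,8R)-7-hydroperoxy-8,9-dihydroxy-3,7-dimethylnon-1-en-4-yl methanesulfonate
Conditions: anhydrous H2O2 in Et2O (excess), H3PMo12O40 (5 mol%), rt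
Reagents that add atoms: hydrogen peroxide, OO
Why: Molybdenum-catalysed perhydrolysis of the epoxide, in which H2O2 should open the activated oxirane in an SN2-like manner at the tertiary carbon (better cation-stabilised and remote from the CH2OH group) with inversion, creating the peroxy-bearing quaternary centre C6 of ring B in the spatial arrangement of the target.

Step 11
Reactants: 22 (3S,4S,7S,8R)-7-hydroperoxy-8,9-dihydroxy-3,7-dimethylnon-1-en-4-yl methanesulfonate
Product: 23 (1R)-1-{(3S,6R)-6-[(2S)-but-3-en-2-yl]-3-methyl-1,2-dioxan-3-yl}ethane-1,2-diol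
Conditions: KOtBu (1.0 equiv), 18-crown-6, THF, 0 °C
Reagents that add atoms: none
Why: Intramolecular alkylation of a hydroperoxide, in which one equivalent of base deprotonates only the OOH group and the peroxy anion displaces the mesylate in a 6-exo-tet SN2 reaction with inversion, closing ring B and setting its C3.

Step 12
Reactants: 23 (1R)-1-{(3S,6R)-6-[(2S)-but-3-en-2-yl]-3-methyl-1,2-dioxan-3-yl}ethane-1,2-diol
Product: 25 (2R)-2-{(3R,6S)-6-[(1R)-1,2-dihydroxyethyl]-6-methyl-1,2-dioxan-3-yl}propanal, via ozonide 24 (not isolated)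
Conditions: O3, CH2Cl2, −78 °C; then Me2S, −78 °C → rt
Reagents that add atoms: ozone, [O-][O+]=O
Why: Ozonolysis of the only remaining C=C bond (the terminal vinyl group) with dimethyl sulfide work-up gives the aldehyde, and the dialkyl peroxide and the free diol are inert to ozone and to the sulfide.

Step 13
Reactants: 25 (2R)-2-{(3R,6S)-6-[(1R)-1,2-dihydroxyethyl]-6-methyl-1,2-dioxan-3-yl}propanal
Product: 26 (2R)-2-{(3R,6S)-6-[(1R)-1,2-dihydroxyethyl]-6-methyl-1,2-dioxan-3-yl}propanoic acid
Conditions: NaClO2, NaH2PO4, 2-methylbut-2-ene, tBuOH/H2O, 0 °C → rt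
Reagents that add atoms: sodium chlorite, [Na+].[O-]Cl=O
Why: Pinnick oxidation converts the aldehyde into the acid under buffered, weakly acidic conditions, which should avoid both epimerisation of the α-centre and β-elimination of the peroxide.

Step 14
Reactants: 26 (2R)-2-{(3R,6S)-6-[(1R)-1,2-dihydroxyethyl]-6-methyl-1,2-dioxan-3-yl}propanoic acid
Product: 27 methyl (2R)-2-{(3R,6S)-6-[(1R)-1,2-dihydroxyethyl]-6-methyl-1,2-dioxan-3-yl}propanoate
Conditions: TMSCHN2, MeOH/PhMe, 0 °C
Reagents that add atoms: (trimethylsilyl)diazomethane, C[Si](C)(C)C=[N+]=[N-]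
Why: Esterification with (trimethylsilyl)diazomethane methylates only the carboxylic acid and leaves the diol and the peroxide alone.

Step 15
Reactants: 27 methyl (2R)-2-{(3R,6S)-6-[(1R)-1,2-dihydroxyethyl]-6-methyl-1,2-dioxan-3-yl}propanoate
Product: 28 methyl (2R)-2-[(3R,6S)-6-formyl-6-methyl-1,2-dioxan-3-yl]propanoate
Conditions: NaIO4, THF/H2O (pH 7 buffer), 0 °C
Reagents that add atoms: none
Why: Periodate glycol cleavage removes the extra carbon as formaldehyde and unmasks the aldehyde on the quaternary peroxy carbon, for which the diol served as a protected form through steps 11 to 14.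

Step 16
Reactants: 12 diethyl [(2,6,6-trimethyl-3-oxocyclohexa-1,4-dien-1-yl)methyl]phosphonate; 28 methyl (2R)-2-[(3R,6S)-6-formyl-6-methyl-1,2-dioxan-3-yl]propanoate
Product: 29 methyl (2R)-2-{(3R,6S)-6-methyl-6-[(E)-2-(2,6,6-trimethyl-3-oxocyclohexa-1,4-dien-1-yl)ethenyl]-1,2-dioxan-3-yl}propanoate
Conditions: 12, LiN(SiMe3)2 (1.0 equiv), THF, −78 °C; then 28, −78 → 0 °C
Reagents that add atoms: none
Why: Vinylogous Horner–Wadsworth–Emmons olefination, in which the carbanion at the CH2–P carbon of 12 adds to the non-enolisable aldehyde 28 and eliminates phosphate to give the E-alkene, the stabilised anion being too weak a base to deprotonate the ester next to the peroxide.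

Step 17
Reactants: 29 methyl (2R)-2-{(3R,6S)-6-methyl-6-[(E)-2-(2,6,6-trimethyl-3-oxocyclohexa-1,4-dien-1-yl)ethenyl]-1,2-dioxan-3-yl}propanoate
Product: 30 diacarperoxide A, methyl (2R)-2-{(3R,6R)-6-methyl-6-[2-(2,6,6-trimethyl-3-oxocyclohex-1-en-1-yl)ethyl]-1,2-dioxan-3-yl}propanoate
Conditions: KO2CN=NCO2K (excess), AcOH, MeOH/CH2Cl2, 0 °C → rt
Reagents that add atoms: none
Why: Diimide transfers H2 in a concerted syn fashion to the two disubstituted C=C bonds (C5=C6 of ring A and the link between the rings), while the tetrasubstituted C2=C3 bond is too hindered and the C=O, ester and O–O bonds are not reduced by diimide, so both helper unsaturations should go in one operation.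

**Compound list**

1 | butane-2,3-dione | CC(=O)C(C)=O | starting material
2 | ethynylmagnesium bromide | C#C[Mg]Br | starting material
3 | 3-hydroxy-3-methylpent-4-yn-2-one (racemic) | CC(=O)C(C)(O)C#C | intermediate
4 | diethyl chlorophosphite | CCOP(Cl)OCC | starting material
5 | diethyl 3-methyl-4-oxopent-1-yn-3-yl phosphite (racemic) | CCOP(OCC)OC(C)(C#C)C(C)=O | intermediate (not isolated)
6 | diethyl (3-methyl-4-oxopenta-1,2-dien-1-yl)phosphonate (racemic allene) | CCOP(=O)(OCC)C=C=C(C)C(C)=O | intermediate
7 | 2-methylpropanal | CC(C)C=O | starting material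
8 | pyrrolidine | C1CCNC1 | starting material
9 | 1-(2-methylprop-1-en-1-yl)pyrrolidine | CC(C)=CN1CCCC1 | intermediate (not isolated)
10 | diethyl {[3,3,5,6-tetramethyl-2-(pyrrolidin-1-yl)-2,3-dihydro-4H-pyran-4-ylidene]methyl}phosphonate (racemic, alkene geometry open) | CCOP(=O)(OCC)C=C1C(C)=C(C)OC(N2CCCC2)C1(C)C | intermediate (not isolated)
11 | diethyl [3-methyl-2-(2-methyl-1-oxopropan-2-yl)-4-oxopent-2-en-1-yl]phosphonate (E/Z mixture, geometry left open on purpose) | CCOP(=O)(OCC)CC(=C(C)C(C)=O)C(C)(C)C=O | intermediate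
12 | diethyl [(2,6,6-trimethyl-3-oxocyclohexa-1,4-dien-1-yl)methyl]phosphonate | CCOP(=O)(OCC)CC1=C(C)C(=O)C=CC1(C)C | intermediate
13 | geranyl acetate | CC(=O)OC/C=C(\C)CCC=C(C)C | starting material
14 | (2E)-5-(5,5-dimethyl-1,2,4-trioxolan-3-yl)-3-methylpent-2-en-1-yl acetate | CC(=O)OC/C=C(\C)CCC1OOC(C)(C)O1 | intermediate (not isolated)
15 | (2E)-3-methyl-6-oxohex-2-en-1-yl acetate | CC(=O)OC/C=C(\C)CCC=O | intermediate
16 | (Z)-crotyldiisopinocampheylborane, Ipc from (−)-α-pinene | C/C=C\CB([C@H]1C[C@H]2C[C@@H]([C@@H]1C)C2(C)C)[C@H]1C[C@H]2C[C@@H]([C@@H]1C)C2(C)C | starting material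
17 | (2E,6S,7S)-6-(diisopinocampheylboranyloxy)-3,7-dimethylnona-2,8-dien-1-yl acetate | C=C[C@H](C)[C@@H](OB([C@H]1C[C@H]2C[C@@H]([C@@H]1C)C2(C)C)[C@H]1C[C@H]2C[C@@H]([C@@H]1C)C2(C)C)CC/C(C)=C/COC(C)=O | intermediate (not isolated)
18 | (2E,6S,7S)-6-hydroxy-3,7-dimethylnona-2,8-dien-1-yl acetate | C=C[C@H](C)[C@@H](O)CC/C(C)=C/COC(C)=O | intermediate
19 | (2E,6S,7S)-3,7-dimethyl-6-(methylsulfonyloxy)nona-2,8-dien-1-yl acetate | C=C[C@H](C)[C@@H](OS(C)(=O)=O)CC/C(C)=C/COC(C)=O | intermediate
20 | (3S,4S,7E)-9-hydroxy-3,7-dimethylnona-1,7-dien-4-yl methanesulfonate | C=C[C@H](C)[C@@H](OS(C)(=O)=O)CC/C(C)=C/CO | intermediate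
21 | {(2R,3R)-3-methyl-3-[(3S,4S)-4-methyl-3-(methylsulfonyloxy)hex-5-en-1-yl]oxiran-2-yl}methanol | C=C[C@H](C)[C@@H](OS(C)(=O)=O)CC[C@@]1(C)O[C@@H]1CO | intermediate
22 | (3S,4S,7S,8R)-7-hydroperoxy-8,9-dihydroxy-3,7-dimethylnon-1-en-4-yl methanesulfonate | C=C[C@H](C)[C@@H](OS(C)(=O)=O)CC[C@](C)(OO)[C@H](O)CO | intermediate
23 | (1R)-1-{(3S,6R)-6-[(2S)-but-3-en-2-yl]-3-methyl-1,2-dioxan-3-yl}ethane-1,2-diol | C=C[C@H](C)[C@H]1CC[C@@](C)([C@H](O)CO)OO1 | intermediate
24 | (1R)-1-{(3S,6R)-3-methyl-6-[(1R)-1-(1,2,4-trioxolan-3-yl)ethyl]-1,2-dioxan-3-yl}ethane-1,2-diol (trioxolane carbon unassigned) | C2OC(OO2)[C@H](C)[C@H]1CC[C@@](C)([C@H](O)CO)OO1 | intermediate (not isolated)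
25 | (2R)-2-{(3R,6S)-6-[(1R)-1,2-dihydroxyethyl]-6-methyl-1,2-dioxan-3-yl}propanal | O=C[C@H](C)[C@H]1CC[C@@](C)([C@H](O)CO)OO1 | intermediate
26 | (2R)-2-{(3R,6S)-6-[(1R)-1,2-dihydroxyethyl]-6-methyl-1,2-dioxan-3-yl}propanoic acid | OC(=O)[C@H](C)[C@H]1CC[C@@](C)([C@H](O)CO)OO1 | intermediate
27 | methyl (2R)-2-{(3R,6S)-6-[(1R)-1,2-dihydroxyethyl]-6-methyl-1,2-dioxan-3-yl}propanoate | COC(=O)[C@H](C)[C@H]1CC[C@@](C)([C@H](O)CO)OO1 | intermediate
28 | methyl (2R)-2-[(3R,6S)-6-formyl-6-methyl-1,2-dioxan-3-yl]propanoate | COC(=O)[C@H](C)[C@H]1CC[C@@](C)(C=O)OO1 | intermediate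
29 | methyl (2R)-2-{(3R,6S)-6-methyl-6-[(E)-2-(2,6,6-trimethyl-3-oxocyclohexa-1,4-dien-1-yl)ethenyl]-1,2-dioxan-3-yl}propanoate | COC(=O)[C@H](C)[C@H]1CC[C@@](C)(/C=C/C2=C(C)C(=O)C=CC2(C)C)OO1 | intermediate
30 | diacarperoxide A, methyl (2R)-2-{(3R,6R)-6-methyl-6-[2-(2,6,6-trimethyl-3-oxocyclohex-1-en-1-yl)ethyl]-1,2-dioxan-3-yl}propanoate | COC(=O)[C@H](C)[C@H]1CC[C@@](C)(CCC2=C(C)C(=O)CCC2(C)C)OO1 | target

**Summary**

Total step count: 17. Longest linear sequence: 13 steps (13 → 30, steps 5 to 17); the ring-A branch (steps 1 to 4) joins in step 16.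

Three steps most likely to fail:

Step 11. The peroxy anion may act as a base instead of a nucleophile (elimination of the mesylate toward the allylic C–H), substitution at the β-branched secondary carbon may be slow, or the β-hydroxy hydroperoxide may fragment under base. The fallback replaces the base-mediated sulfonate displacement by a silver-assisted halide displacement. It sets out from 15: (E)-crotyldiisopinocampheylborane with Ipc groups from (+)-α-pinene should give the anti alcohol (2E,6R,7S)-6-hydroxy-3,7-dimethylnona-2,8-dien-1-yl acetate F2; Appel bromination (CBr4, PPh3) with inversion gives (2E,6S,7S)-6-bromo-3,7-dimethylnona-2,8-dien-1-yl acetate F3; methanolysis (K2CO3, MeOH) gives (2E,6S,7S)-6-bromo-3,7-dimethylnona-2,8-dien-1-ol F4; Sharpless epoxidation with D-(−)-diethyl tartrate gives {(2R,3R)-3-[(3S,4S)-3-bromo-4-methylhex-5-en-1-yl]-3-methyloxiran-2-yl}methanol F5; perhydrolysis as in step 10 gives (2R,3S,6S,7S)-6-bromo-3-hydroperoxy-3,7-dimethylnon-8-ene-1,2-diol F6; silver trifluoroacetate AgO2CCF3 in CH2Cl2 then closes the ring with inversion under non-basic conditions, and the route is rejoined at 23.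

Step 3. The doubly activated allene may oligomerise or give [2+2] adducts with the enamine instead of the open Michael adduct. The fallback uses a Lewis-acid-mediated Mukaiyama–Michael addition. It sets out from 7, which is silylated (TMSCl, Et3N, NaI, MeCN) to trimethyl[(2-methylprop-1-en-1-yl)oxy]silane F1; F1 is added to 6 with TiCl4 in CH2Cl2 at −78 °C, and aqueous work-up returns to the route at 11.

Step 17. Diimide may reduce the hindered, conjugated C5=C6 bond of ring A only partly, which would leave mixtures at the last step. The fallback moves this reduction to the fragment stage. It sets out from 12, which is hydrogenated (H2, Pd/C, EtOAc) at the disubstituted ring alkene to diethyl [(2,6,6-trimethyl-3-oxocyclohex-1-en-1-yl)methyl]phosphonate F7; olefination of 28 with F7 as in step 16 gives methyl (2R)-2-{(3R,6S)-6-methyl-6-[(E)-2-(2,6,6-trimethyl-3-oxocyclohex-1-en-1-yl)ethenyl]-1,2-dioxan-3-yl}propanoate F8, and diimide then has to reduce only the side-chain alkene, which returns to the route at 30.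

**Further compounds**

F1 | step 3 | trimethyl[(2-methylprop-1-en-1-yl)oxy]silane | CC(C)=CO[Si](C)(C)C
F2 | step 11 | (2E,6R,7S)-6-hydroxy-3,7-dimethylnona-2,8-dien-1-yl acetate | C=C[C@H](C)[C@H](O)CC/C(C)=C/COC(C)=O
F3 | step 11 | (2E,6S,7S)-6-bromo-3,7-dimethylnona-2,8-dien-1-yl acetate | C=C[C@H](C)[C@@H](Br)CC/C(C)=C/COC(C)=O
F4 | step 11 | (2E,6S,7S)-6-bromo-3,7-dimethylnona-2,8-dien-1-ol | C=C[C@H](C)[C@@H](Br)CC/C(C)=C/CO
F5 | step 11 | {(2R,3R)-3-[(3S,4S)-3-bromo-4-methylhex-5-en-1-yl]-3-methyloxiran-2-yl}methanol | C=C[C@H](C)[C@@H](Br)CC[C@@]1(C)O[C@@H]1CO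
F6 | step 11 | (2R,3S,6S,7S)-6-bromo-3-hydroperoxy-3,7-dimethylnon-8-ene-1,2-diol | C=C[C@H](C)[C@@H](Br)CC[C@](C)(OO)[C@H](O)CO
F7 | step 17 | diethyl [(2,6,6-trimethyl-3-oxocyclohex-1-en-1-yl)methyl]phosphonate | CCOP(=O)(OCC)CC1=C(C)C(=O)CCC1(C)C
F8 | step 17 | methyl (2R)-2-{(3R,6S)-6-methyl-6-[(E)-2-(2,6,6-trimethyl-3-oxocyclohex-1-en-1-yl)ethenyl]-1,2-dioxan-3-yl}propanoate | COC(=O)[C@H](C)[C@H]1CC[C@@](C)(/C=C/C2=C(C)C(=O)CCC2(C)C)OO1
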